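This closed vessel, in the alpha run, holds catalyst at 2.00% of the starting material, and what you want to know is how soon c(target) flattens.

| flask | starting material | catalyst | time |
|---|---|---|---|
| gamma | 0.0500 M | 5.00 × 10⁻⁴ M |  |
| epsilon | 0.0250 M | 5.00 × 10⁻⁴ M |  |
| alpha | 0.0500 M | 0.00100 M |  |
| zeta | 0.0750 M | 5.00 × 10⁻⁴ M |  |
| beta | 0.0500 M | 0.00320 M | 27 min |

| run | time / min | [target] / M |
|---|---|---|
| gamma run | 1.1 | 0.00158 |
| gamma run | 2.1 | 0.00342 |
| gamma run | 3.9 | 0.00584 |
| gamma run | 7.5 | 0.01034 |
| gamma run | 14 | 0.01533 |
| gamma run | 27 | 0.01967 |
| epsilon run | 1.1 | 0.00109 |
| epsilon run | 2.1 | 0.00180 |
| epsilon run | 3.9 | 0.00355 |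
| epsilon run | 7.5 | 0.00530 |
| epsilon run | 14 | 0.00805 |
| epsilon run | 27 | 0.01012 |
| alpha run | 1.1 | 0.00370 |
| alpha run | 2.1 | 0.00683 |
| alpha run | 3.9 | 0.01140 |
| alpha run | 7.5 | 0.01736 |
| alpha run | 14 | 0.02235 |
| alpha run | 27 | 0.02391 |
| zeta run | 1.1 | 0.00240 |
| zeta run | 2.1 | 0.00452 |
| zeta run | 3.9 | 0.00847 |
| zeta run | 7.5 | 0.01450 |
| zeta run | 14 | 0.02245 |
| zeta run | 27 | 0.02884 |

(standard deviation of a reading: 2 × 10⁻⁴ M)

* the exponent of [starting material] in the starting rate at the charge of the gamma run (at the point where two percent of the starting material have become target) (one fixed amount of target, the same in the runs compared)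
* the exponent of [catalyst] in the starting rate at the charge of the gamma run (at the point where two percent of the starting material have become target)
* target in the beta run at 27 min, as a share of the starting material charged

- Overall: starting material -> target, with catalyst as catalyst.
- Constant volume, constant temperature.
- A reading of a species includes what of it is bound.
- An order is taken over about fifteen percent of the charge, up and down.

Run it in slow motion, beginning with the first instants, while c(target) is still small. At 2.1 min, raising the catalyst by a factor 2.00 (gamma to alpha) multiplies c(target) by 2.00, so I read an order in catalyst of 0.998. Raising the starting material by a factor 3.00 (epsilon to zeta) multiplies it by 2.51, so I read an order in starting material of 0.838. These are ratios at one time, not at one amount of target; they carry the scatter of small readings, and the second spans a wider range of charge than the order asked.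

In the middle the alpha curve bends. The alpha flask opens at 0.00336 M/min and shows 0.02391 M at its last reading. Dividing that reading by the opening rate gives the approach time, 7.11 min: the time the alpha flask would need to reach that reading at its opening pace. It stands for the relaxation time if the approach is first-order. Since the order in catalyst reads near one, I let the opening rate grow with catalyst and keep the level as a share of the charge, so the approach time shrinks in proportion to the catalyst.

At the end, treat the last alpha reading as the level minus a small correction. On a first-order approach the gap left after 27 min is 2.24%, which puts my estimate of the alpha level at 0.0245 M, or 48.9% of the alpha charge. The beta flask has the same charge of starting material, and I reckon its approach time at 2.22 min. Its 27 min therefore spans 12.2 approach times, and the gap I reckon for it is <0.001%. My reckoning for beta is 48.9%.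

The forecast gave orders of 0.93 in starting material and 1.1 in catalyst with 50% for beta, and said of the flattening in alpha, “That looks like an equilibrium”.

The simulation gives orders of 0.83 and 1.0, and 49.9% for beta.

    catalyst + starting material ⇌ catalyst-substrate complex, settled at all times (5.240 /M)
    catalyst-substrate complex ⇌ target + catalyst (16.86 /min, 45.42 /M/min)
    target → decomposed product (0.009060 /min)
    starting material → decomposed substrate (0.01230 /min)

In the beta flask, the conversion of catalyst-substrate complex into target and its reverse carried c(target) up on the scale of my approach time of 2.22 min, far shorter than the lifetimes against decomposition, 81.3 min for starting material and 110 min for target. For the rest of the 27 min, c(target) stood near 1.95 times c(starting material) while both drained into decomposed substrate and decomposed product, and at 27 min the target was 49.9% of the charge.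

(The runs are simulated for substances that don't exist; noise was put on by code.)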